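**Retrosynthetic overview**

1. Sigmoidin A is taken back to its tetrakis(methoxymethyl) ether, and the four acetals are removed last by acid methanolysis.
2. Ring C is cut at O1–C8a and C4–C4a. On ring A the ether oxygen O1 (on C8a) and the C4 carbonyl (on C4a) are ortho neighbours and C4a is flanked by the C5 oxygen, the pattern left when an alkoxide and then an acyl group add across a 3-alkoxy aryne. The partners are 3,5-bis(methoxymethoxy)benzyne (silyl triflate from phloroglucinol) and the (S)-beta-hydroxy ester of ring B, used as its O-trimethylsilyl ether so that fluoride frees the alkoxide with no O–H proton in the flask.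
3. The S carbinol (later C2) is set by asymmetric transfer hydrogenation of the beta-keto ester, made by Claisen condensation of the ring B methyl ketone with dimethyl carbonate. 3,4-Dihydroxyacetophenone replaces the aldehyde so that no Lewis acid meets an ortho-prenyl carbonyl compound.
4. Both prenyl groups come from one double aromatic Claisen rearrangement of the bis(1,1-dimethylallyl) ether (O3 to C2, O4 to C5).
5. Ring order: rings A and B are bought; ring C is the only ring formed (step 11).

Key step: step 11

**Route**

Step 1
Reactants: 1 3,4-dihydroxyacetophenone; 2 3-chloro-3-methylbut-1-yne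
Product: 3 1-[3,4-bis(2-methylbut-3-yn-2-yloxy)phenyl]ethanone
Conditions: 2 (3 equiv), DBU, CuCl2·2H2O (1 mol%), MeCN, 0 °C → rt, argon
Reagents that add atoms: none
Why: Copper-catalysed O-propargylation of phenoxides by a tertiary propargylic chloride is the standard entry to aryl 1,1-dimethylpropargyl ethers and should leave the ketone untouched.

Step 2
Reactants: 3 1-[3,4-bis(2-methylbut-3-yn-2-yloxy)phenyl]ethanone
Product: 4 1-[3,4-bis(2-methylbut-3-en-2-yloxy)phenyl]ethanone
Conditions: H2 (1 atm), Pd on CaCO3 poisoned with Pb(OAc)2 (Lindlar catalyst), quinoline, EtOAc, rt, stopped after 2 equiv H2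
Reagents that add atoms: none
Why: Lindlar semi-hydrogenation should stop at the vinyl stage for both terminal alkynes when hydrogen uptake is followed, and the aryl ketone is not reduced.

Step 3
Reactants: 4 1-[3,4-bis(2-methylbut-3-en-2-yloxy)phenyl]ethanone
Product: 5 1-[3,4-dihydroxy-2,5-bis(3-methylbut-2-enyl)phenyl]ethanone
Conditions: PhNEt2, 150 °C, argon
Reagents that add atoms: none
Why: Double aromatic Claisen [3,3] rearrangement: each tertiary allyl ether has one free ortho carbon (O3 to C2, O4 to C5), and the allyl inversion turns the 1,1-dimethylallyl group into the 3-methylbut-2-enyl group.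

Step 4
Reactants: 5 1-[3,4-dihydroxy-2,5-bis(3-methylbut-2-enyl)phenyl]ethanone
Product: 6 1-[3,4-bis(methoxymethoxy)-2,5-bis(3-methylbut-2-enyl)phenyl]ethanone
Conditions: MOMCl, iPr2NEt, Bu4NI (cat.), CH2Cl2, 0 → 40 °C
Reagents that add atoms: chloromethyl methyl ether, COCCl
Why: O-alkylation of both phenols with MOMCl and a hindered amine base (Williamson-type acetal formation) removes the air-sensitive catechol and its acidic protons before the enolate chemistry.

Step 5
Reactants: 6 1-[3,4-bis(methoxymethoxy)-2,5-bis(3-methylbut-2-enyl)phenyl]ethanone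
Product: 7 methyl 3-[3,4-bis(methoxymethoxy)-2,5-bis(3-methylbut-2-enyl)phenyl]-3-oxopropanoate
Conditions: NaH, (MeO)2CO, THF, 65 °C; AcOH quench
Reagents that add atoms: dimethyl carbonate, COC(=O)OC
Why: Crossed Claisen condensation of the methyl ketone enolate with dimethyl carbonate, driven by deprotonation of the beta-keto ester formed; MOM ethers and prenyl groups are inert to the base.

Step 6
Reactants: 7 methyl 3-[3,4-bis(methoxymethoxy)-2,5-bis(3-methylbut-2-enyl)phenyl]-3-oxopropanoate
Product: 8 methyl (S)-3-hydroxy-3-[3,4-bis(methoxymethoxy)-2,5-bis(3-methylbut-2-enyl)phenyl]propanoate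
Conditions: RuCl[(S,S)-TsDPEN](p-cymene) (1 mol%), HCO2H/Et3N (5:2), EtOAc, 35 °C
Reagents that add atoms: none
Why: Noyori–Ikariya asymmetric transfer hydrogenation: with the (S,S) ligand the hydride should go to the Re face of the aryl ketone (aryl held by the CH–pi contact to the cymene), setting the carbinol as S, and the outer-sphere mechanism leaves the trisubstituted alkenes alone.

Step 7
Reactants: 8 methyl (S)-3-hydroxy-3-[3,4-bis(methoxymethoxy)-2,5-bis(3-methylbut-2-enyl)phenyl]propanoate
Product: 9 methyl (S)-3-[3,4-bis(methoxymethoxy)-2,5-bis(3-methylbut-2-enyl)phenyl]-3-(trimethylsilyloxy)propanoate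
Conditions: TMSCl, imidazole, CH2Cl2, 0 °C; filtration through Et3N-washed silica
Reagents that add atoms: chlorotrimethylsilane, C[Si](C)(C)Cl
Why: Routine O-silylation of a secondary alcohol; it removes the only O–H proton so that fluoride can later release the alkoxide under aprotic conditions.

Step 8
Reactants: 10 phloroglucinol
Product: 11 3,5-bis(methoxymethoxy)phenol
Conditions: MOMCl (2.0 equiv), iPr2NEt, DMF, 0 °C → rt; chromatography
Reagents that add atoms: chloromethyl methyl ether, COCCl
Why: Statistical O-alkylation of three equivalent phenols with two equivalents of MOMCl; the mono and tris ethers that also form are separated on silica.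

Step 9
Reactants: 11 3,5-bis(methoxymethoxy)phenol
Product: 12 2-bromo-3,5-bis(methoxymethoxy)phenol
Conditions: NBS (1.0 equiv), iPr2NH (10 mol%), CH2Cl2, −78 → 0 °C
Reagents that add atoms: N-bromosuccinimide, O=C1CCC(=O)N1Br
Why: Amine-catalysed ortho-selective electrophilic bromination of a phenol (the N-bromoamine is delivered through a hydrogen bond to the OH); the two ortho positions are equivalent.

Step 10
Reactants: 12 2-bromo-3,5-bis(methoxymethoxy)phenol
Product: 15 3,5-bis(methoxymethoxy)-2-(trimethylsilyl)phenyl trifluoromethanesulfonate, via aryl trimethylsilyl ether 13 (not isolated), via lithium 2-silylphenoxide 14 (not isolated)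
Conditions: HMDS, THF, 65 °C, then evaporation; n-BuLi, THF, −78 °C; Tf2O, −78 °C
Reagents that add atoms: hexamethyldisilazane, C[Si](C)(C)N[Si](C)(C)C; trifluoromethanesulfonic anhydride, O=S(=O)(OS(=O)(=O)C(F)(F)F)C(F)(F)F
Why: O-silylation, bromine–lithium exchange and anionic 1,3-silyl shift from O to C (retro-Brook rearrangement) give the ortho-silyl phenoxide, which is triflated in the same flask; this is the standard preparation of ortho-silylaryl triflates.

Step 11
Reactants: 9 methyl (S)-3-[3,4-bis(methoxymethoxy)-2,5-bis(3-methylbut-2-enyl)phenyl]-3-(trimethylsilyloxy)propanoate; 15 3,5-bis(methoxymethoxy)-2-(trimethylsilyl)phenyl trifluoromethanesulfonate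
Product: 18 (S)-sigmoidin A tetrakis(methoxymethyl) ether, via aryne 16 (not isolated), via cesium alkoxide 17 (not isolated)
Conditions: CsF, 18-crown-6, THF, 0 → 20 °C, 15 (1.6 equiv) added over 4 h; pH 7 buffer
Reagents that add atoms: none
Why: Proposed new method: fluoride removes SiMe3 from 15 and triflate leaves to give aryne 16, while fluoride (and then the methoxide expelled in each turnover) takes SiMe3 from the oxygen of 9, so that cesium alkoxide 17 is present in low concentration and the flask holds no O–H proton. Alkoxide 17 adds to the aryne carbon remote from the flanking methoxymethoxy group (the future C8a), the flatter and more electrophilic end of the distorted 3-alkoxy aryne, which leaves the carbanion on the future C4a beside the inductively withdrawing C5 oxygen. This aryl anion attacks the methyl ester carbonyl in a 6-exo-trig closure of ring C and the tetrahedral intermediate expels methoxide, which is silylated by 9 or by Me3SiF and so neither protonates an aryl anion as methanol nor opens ring C by retro-oxa-Michael reaction. The closest known reactions are the xanthone synthesis from arynes and salicylate esters (phenoxide addition followed by acylation on the ester) and the acyl-alkylation of arynes by beta-keto esters; a secondary aliphatic alkoxide as the oxygen partner is the untested element. No stereocentre is formed, and C2 keeps the S configuration of step 6 because its C–O bond is not broken. The step needs O-addition to outrun the ene reaction of the aryne with the prenyl groups and acylation to outrun proton capture and abstraction of the C3 proton, for which the anionic nucleophile, the aprotic THF medium, slow addition of 15 and the six-membered transition state are relied on.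

Step 12
Reactants: 18 (S)-sigmoidin A tetrakis(methoxymethyl) ether
Product: 19 sigmoidin A
Conditions: 3 M aq. HCl, MeOH, 40 °C
Reagents that add atoms: none
Why: Acid-catalysed acetal methanolysis of the four MOM ethers; dilute acid forms no enolate, so C2 should stay S, and short exposure limits addition of the freed phenols to the prenyl double bonds.

**Compound list**

1 | 3,4-dihydroxyacetophenone | CC(=O)c1ccc(O)c(O)c1 | starting material
2 | 3-chloro-3-methylbut-1-yne | CC(C)(Cl)C#C | starting material
3 | 1-[3,4-bis(2-methylbut-3-yn-2-yloxy)phenyl]ethanone | CC(=O)c1ccc(OC(C)(C)C#C)c(OC(C)(C)C#C)c1 | intermediate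
4 | 1-[3,4-bis(2-methylbut-3-en-2-yloxy)phenyl]ethanone | CC(=O)c1ccc(OC(C)(C)C=C)c(OC(C)(C)C=C)c1 | intermediate
5 | 1-[3,4-dihydroxy-2,5-bis(3-methylbut-2-enyl)phenyl]ethanone | CC(=O)c1cc(CC=C(C)C)c(O)c(O)c1CC=C(C)C | intermediate
6 | 1-[3,4-bis(methoxymethoxy)-2,5-bis(3-methylbut-2-enyl)phenyl]ethanone | CC(=O)c1cc(CC=C(C)C)c(OCOC)c(OCOC)c1CC=C(C)C | intermediate
7 | methyl 3-[3,4-bis(methoxymethoxy)-2,5-bis(3-methylbut-2-enyl)phenyl]-3-oxopropanoate | COC(=O)CC(=O)c1cc(CC=C(C)C)c(OCOC)c(OCOC)c1CC=C(C)C | intermediate
8 | methyl (S)-3-hydroxy-3-[3,4-bis(methoxymethoxy)-2,5-bis(3-methylbut-2-enyl)phenyl]propanoate | CC(C)=CCc1cc([C@@H](O)CC(=O)OC)c(CC=C(C)C)c(OCOC)c1OCOC | intermediate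
9 | methyl (S)-3-[3,4-bis(methoxymethoxy)-2,5-bis(3-methylbut-2-enyl)phenyl]-3-(trimethylsilyloxy)propanoate | CC(C)=CCc1cc([C@@H](O[Si](C)(C)C)CC(=O)OC)c(CC=C(C)C)c(OCOC)c1OCOC | intermediate
10 | phloroglucinol (benzene-1,3,5-triol) | Oc1cc(O)cc(O)c1 | starting material
11 | 3,5-bis(methoxymethoxy)phenol | COCOc1cc(O)cc(OCOC)c1 | intermediate
12 | 2-bromo-3,5-bis(methoxymethoxy)phenol | COCOc1cc(O)c(Br)c(OCOC)c1 | intermediate
13 | [2-bromo-3,5-bis(methoxymethoxy)phenoxy]trimethylsilane | COCOc1cc(O[Si](C)(C)C)c(Br)c(OCOC)c1 | intermediate
14 | lithium 3,5-bis(methoxymethoxy)-2-(trimethylsilyl)phenoxide | [Li+].[O-]c1cc(OCOC)cc(OCOC)c1[Si](C)(C)C | intermediate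
15 | 3,5-bis(methoxymethoxy)-2-(trimethylsilyl)phenyl trifluoromethanesulfonate | COCOc1cc(OCOC)c([Si](C)(C)C)c(OS(=O)(=O)C(F)(F)F)c1 | intermediate
16 | 3,5-bis(methoxymethoxy)benzyne | COCOC1=CC(OCOC)=CC#C1 | intermediate
17 | cesium (S)-1-[3,4-bis(methoxymethoxy)-2,5-bis(3-methylbut-2-enyl)phenyl]-3-methoxy-3-oxopropan-1-olate | CC(C)=CCc1cc([C@@H]([O-])CC(=O)OC)c(CC=C(C)C)c(OCOC)c1OCOC.[Cs+] | intermediate
18 | (S)-sigmoidin A tetrakis(methoxymethyl) ether, (2S)-2-[3,4-bis(methoxymethoxy)-2,5-bis(3-methylbut-2-enyl)phenyl]-5,7-bis(methoxymethoxy)chroman-4-one | CC(C)=CCc1cc([C@@H]2CC(=O)c3c(OCOC)cc(OCOC)cc3O2)c(CC=C(C)C)c(OCOC)c1OCOC | intermediate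
19 | sigmoidin A, (2S)-2-[3,4-dihydroxy-2,5-bis(3-methylbut-2-enyl)phenyl]-5,7-dihydroxychroman-4-one | CC(C)=CCc1cc([C@@H]2CC(=O)c3c(O)cc(O)cc3O2)c(CC=C(C)C)c(O)c1O | target

**Step count**

Total steps: 12. Longest linear sequence: 9 steps (steps 1 to 7, then 11 and 12).

**Steps most likely to fail**

Step 11 (proposed new method). The aryl anion may capture a proton before it acylates, which would stop the reaction at the open aryl ether. The aryne may be consumed by ene reaction with the prenyl groups. Abstraction of the C3 proton may lead to elimination of the aryloxide, and base may open ring C with loss of configuration at C2. The fallback builds the same two bonds one after the other by known chemistry; it sets out from 7 (and uses 12 from step 9) and comes back at 18. Transfer hydrogenation of 7 with RuCl[(R,R)-TsDPEN](p-cymene) and HCO2H/Et3N would give methyl (R)-3-hydroxy-3-[3,4-bis(methoxymethoxy)-2,5-bis(3-methylbut-2-enyl)phenyl]propanoate F1. Mitsunobu etherification of this alcohol with bromophenol 12 (PPh3, DIAD, toluene, 0 °C) inverts the carbinol and should give methyl (S)-3-[2-bromo-3,5-bis(methoxymethoxy)phenoxy]-3-[3,4-bis(methoxymethoxy)-2,5-bis(3-methylbut-2-enyl)phenyl]propanoate F2. Bromine–lithium exchange (n-BuLi, THF, −100 °C) followed by Parham cyclisation of the aryllithium onto the ester closes ring C to 18, which goes on to step 12.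

Step 3. The tertiary allyl groups may be lost as isoprene, the group on O3 may migrate by the para pathway to C6 in place of the crowded C2, and the freed phenols may add to the new prenyl groups to give chromans. The fallback replaces the sigmatropic route by cross-coupling; it sets out from 1 and comes back at 6, so steps 1 to 4 are bypassed. Bromination of 1 (Br2, NaOAc, AcOH), in which each hydroxyl sends bromine to its single free ortho carbon, should give 1-(2,5-dibromo-3,4-dihydroxyphenyl)ethanone F3. Protection with MOMCl and iPr2NEt would give 1-[2,5-dibromo-3,4-bis(methoxymethoxy)phenyl]ethanone F4. Double Stille coupling with tributyl(3-methylbut-2-enyl)stannane (Pd(PPh3)4, CuI, CsF, DMF, 90 °C) would then give 6.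

Step 1. The second etherification, next to the first tertiary ether, may stay incomplete, and the copper salt may oxidise the catecholate. The fallback changes the O-alkylation from copper-propargyl to palladium-allyl chemistry; it sets out from 1 and comes back at 4, so step 2 is bypassed as well. Treatment of 1 with tert-butyl 2-methylbut-3-en-2-yl carbonate and Pd(PPh3)4 in THF at 0 °C → rt should give 4 directly, because the phenoxide attacks the more substituted end of the prenyl palladium complex; compounds outside the list: none F0.

**Further compounds**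

F1 | step 11 | methyl (R)-3-hydroxy-3-[3,4-bis(methoxymethoxy)-2,5-bis(3-methylbut-2-enyl)phenyl]propanoate | CC(C)=CCc1cc([C@H](O)CC(=O)OC)c(CC=C(C)C)c(OCOC)c1OCOC
F2 | step 11 | methyl (S)-3-[2-bromo-3,5-bis(methoxymethoxy)phenoxy]-3-[3,4-bis(methoxymethoxy)-2,5-bis(3-methylbut-2-enyl)phenyl]propanoate | CC(C)=CCc1cc([C@@H](Oc2cc(OCOC)cc(OCOC)c2Br)CC(=O)OC)c(CC=C(C)C)c(OCOC)c1OCOC
F3 | step 3 | 1-(2,5-dibromo-3,4-dihydroxyphenyl)ethanone | CC(=O)c1cc(Br)c(O)c(O)c1Br
F4 | step 3 | 1-[2,5-dibromo-3,4-bis(methoxymethoxy)phenyl]ethanone | CC(=O)c1cc(Br)c(OCOC)c(OCOC)c1Br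
F0 | step 1 | none | none
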